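**Plan**

- Retrosynthetic cuts, in order: the four O–CH3 bonds; the flavone C4–C4a bond (intramolecular Friedel–Crafts acylation); the enol ether bond O1–C2 (phenol plus arylpropiolate); the biaryl bond between coumarin C8 and flavone C6 (Negishi); finally C8–I of the coumarin and the C–OH bond of the ring A phenol.
- Forward order: the coumarin rings come intact from umbelliferone, the biaryl bond is made first, the aryl vinyl ether second, and the pyranone ring of the flavone is the only ring built, directly before deprotection.
- Enabling feature: flavone O1 lies para to C6 on ring A and the C5 and C7 oxygens flank C6, so ring A is a 4-aryl-3,5-dimethoxyphenol whose two free ortho carbons are equivalent; either one becomes C4a and both give the 6-aryl flavone.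
- Stereochemistry: the target has no stereocentre; the enol ether geometry comes from anti addition and disappears on ring closure; the biaryl axis is formed without control.

Key step: step 10

Remark: the target is drawn without a descriptor for the biaryl axis, so the route is planned for material that is racemic about this axis; the enol ether of 15 and 16 is written Z, and any E isomer would be carried along because it converges in step 10.

**Route**

Step 1
Reactants: 1 umbelliferone (7-hydroxychromen-2-one)
Product: 2 7-hydroxy-8-iodochromen-2-one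
Conditions: I2, KI, 20% aq NH3, 0 °C → rt; then 2 M H2SO4
Reagents that add atoms: iodine, II
Why: Electrophilic aromatic iodination of the phenoxide should occur at C8, the carbon ortho to O7 and next to the ring oxygen, which is the most nucleophilic position of umbelliferone under these standard aqueous ammonia conditions.

Step 2
Reactants: 2 7-hydroxy-8-iodochromen-2-one
Product: 3 8-iodo-7-methoxychromen-2-one
Conditions: MeI, K2CO3, acetone, reflux
Reagents that add atoms: iodomethane, CI
Why: Williamson ether synthesis on an acidic coumarin phenol; carbonate in acetone should leave the lactone closed.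

Step 3
Reactants: 4 2-bromo-1,3-dimethoxybenzene
Product: 6 4-bromo-3,5-dimethoxyphenol, via pinacol boronate 5 (not isolated)
Conditions: B2pin2 (0.6 equiv), [Ir(OMe)(cod)]2 (1.5 mol%), 4,4'-di-tert-butyl-2,2'-bipyridine (3 mol%), THF, 80 °C; then 30% aq H2O2, 2 M NaOH, 0 °C → rt; HCl work-up
Reagents that add atoms: hydrogen peroxide, OO
Why: Iridium-catalysed C–H borylation is sterically controlled and should take place only at C5, the one C–H without an ortho substituent, and alkaline peroxide oxidation of the aryl boronate (aryl migration from boron to oxygen) then gives the phenol with the C–Br bond untouched.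

Step 4
Reactants: 6 4-bromo-3,5-dimethoxyphenol
Product: 7 (4-bromo-3,5-dimethoxyphenoxy)tri(propan-2-yl)silane
Conditions: iPr3SiCl, imidazole, DMF, rt
Reagents that add atoms: chlorotri(propan-2-yl)silane, CC(C)[Si](Cl)(C(C)C)C(C)C
Why: Standard silylation of an unhindered phenol; the bulky silyl ether is chosen to survive the aryllithium and arylzinc stages of the next step.

Step 5
Reactants: 7 (4-bromo-3,5-dimethoxyphenoxy)tri(propan-2-yl)silane; 3 8-iodo-7-methoxychromen-2-one
Product: 10 8-[2,6-dimethoxy-4-(triisopropylsilyloxy)phenyl]-7-methoxychromen-2-one, via aryllithium 8 (not isolated), via arylzinc chloride 9 (not isolated)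
Conditions: 7 (1.5 equiv), n-BuLi, THF, −78 °C; ZnCl2, −78 °C → rt; then 3, Pd2(dba)3 (2.5 mol%), RuPhos (2-dicyclohexylphosphino-2',6'-diisopropoxybiphenyl, 10 mol%), THF, 65 °C
Reagents that add atoms: none
Why: Bromine–lithium exchange and transmetalation give an arylzinc chloride that tolerates the lactone, and Negishi cross-coupling with the aryl iodide on zerovalent palladium bearing a bulky dialkylbiarylphosphine is the established way to biaryls with four small ortho substituents.

Step 6
Reactants: 10 8-[2,6-dimethoxy-4-(triisopropylsilyloxy)phenyl]-7-methoxychromen-2-one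
Product: 11 8-(4-hydroxy-2,6-dimethoxyphenyl)-7-methoxychromen-2-one
Conditions: Bu4NF, AcOH, THF, 0 °C → rt
Reagents that add atoms: none
Why: Fluoride-mediated desilylation driven by the Si–F bond; the acetic acid buffer keeps the medium from becoming basic enough to touch the coumarin.

Step 7
Reactants: 12 1-ethynyl-4-methoxybenzene
Product: 14 tert-butyl 3-(4-methoxyphenyl)prop-2-ynoate, via lithium acetylide 13 (not isolated)
Conditions: n-BuLi, THF, −78 °C; Boc2O, −78 → 0 °C; aq NH4Cl
Reagents that add atoms: di-tert-butyl dicarbonate, CC(C)(C)OC(=O)OC(=O)OC(C)(C)C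
Why: Alkoxycarbonylation of a lithium acetylide with Boc2O is a routine entry to tert-butyl alkynoates, and the tert-butyl ester is chosen so that the acid can later be freed without hydroxide.

Step 8
Reactants: 11 8-(4-hydroxy-2,6-dimethoxyphenyl)-7-methoxychromen-2-one; 14 tert-butyl 3-(4-methoxyphenyl)prop-2-ynoate
Product: 15 tert-butyl (Z)-3-[3,5-dimethoxy-4-(7-methoxy-2-oxochromen-8-yl)phenoxy]-3-(4-methoxyphenyl)prop-2-enoate
Conditions: Cs2CO3 (0.3 equiv), DMF, 70 °C
Reagents that add atoms: none
Why: Base-catalysed oxa-Michael addition of the unhindered phenoxide to the β-carbon of the ynoate, with anti protonation placing the aryloxy group cis to the ester (Z).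

Step 9
Reactants: 15 tert-butyl (Z)-3-[3,5-dimethoxy-4-(7-methoxy-2-oxochromen-8-yl)phenoxy]-3-(4-methoxyphenyl)prop-2-enoate
Product: 16 (Z)-3-[3,5-dimethoxy-4-(7-methoxy-2-oxochromen-8-yl)phenoxy]-3-(4-methoxyphenyl)prop-2-enoic acid
Conditions: CF3CO2H, CH2Cl2 (1:4), 0 °C → rt
Reagents that add atoms: none
Why: Acidolysis of the tert-butyl ester with loss of isobutene leaves the lactone and methyl ethers alone, and tert-butylation of ring A is not expected because each of its free carbons is flanked by two oxygen substituents.

Step 10
Reactants: 16 (Z)-3-[3,5-dimethoxy-4-(7-methoxy-2-oxochromen-8-yl)phenoxy]-3-(4-methoxyphenyl)prop-2-enoic acid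
Product: 17 5,7-dimethoxy-6-(7-methoxy-2-oxochromen-8-yl)-2-(4-methoxyphenyl)chromen-4-one
Conditions: P2O5 in MeSO3H (1:10 w/w), rt → 45 °C; ice water
Reagents that add atoms: none
Why: P2O5 in MeSO3H turns the acid into a mixed anhydride and then the acylium ion, which the Z enol ether holds over ring A; attack of the ring carbon ortho to the ether oxygen, ortho to one methoxy group and para to the other forms C4–C4a, and loss of a proton gives the aromatic pyranone. The closest known reaction is the classical cyclodehydration of 3-aryloxycinnamic acids to flavones, an intramolecular Friedel–Crafts acylation. The pyranone closes as a six-membered ring with the acylium C=O exocyclic and the attacked arene bond (the future C4a–C8a) inside the new ring. No stereocentre is formed. The step needs site selectivity against closure onto the 4-methoxyphenyl ring (a five-membered indenone closure at a carbon meta to its methoxy group, possible only from the E isomer) and against the lactone-deactivated coumarin ring; ring A is favoured by both electronics and ring size, and acid-mediated E/Z equilibration of the push-pull alkene feeds any E isomer into the same closure. The choice between a 6-aryl and an 8-aryl flavone does not arise, because the two free ortho carbons of the 4-aryl-3,5-dimethoxyphenoxy ring are interchanged by its local twofold symmetry.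

Step 11
Reactants: 17 5,7-dimethoxy-6-(7-methoxy-2-oxochromen-8-yl)-2-(4-methoxyphenyl)chromen-4-one
Product: 18 5,7-dihydroxy-6-(7-hydroxy-2-oxochromen-8-yl)-2-(4-hydroxyphenyl)chromen-4-one
Conditions: BBr3 (12 equiv), CH2Cl2, −78 °C → rt (40 °C if needed); then H2O
Reagents that add atoms: none
Why: Lewis acid ether cleavage (boron coordination to each ether oxygen, bromide attack on methyl) should remove all four aryl methyl ethers, the chelated 5-methoxy group first, while the lactone and the pyranone survive.

**Compound list**

1 | umbelliferone (7-hydroxychromen-2-one) | O=c1ccc2ccc(O)cc2o1 | starting material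
2 | 7-hydroxy-8-iodochromen-2-one | O=c1ccc2ccc(O)c(I)c2o1 | intermediate
3 | 8-iodo-7-methoxychromen-2-one | COc1ccc2ccc(=O)oc2c1I | intermediate
4 | 2-bromo-1,3-dimethoxybenzene | COc1cccc(OC)c1Br | starting material
5 | 2-(4-bromo-3,5-dimethoxyphenyl)-4,4,5,5-tetramethyl-1,3,2-dioxaborolane | COc1cc(B2OC(C)(C)C(C)(C)O2)cc(OC)c1Br | intermediate (not isolated)
6 | 4-bromo-3,5-dimethoxyphenol | COc1cc(O)cc(OC)c1Br | intermediate
7 | (4-bromo-3,5-dimethoxyphenoxy)tri(propan-2-yl)silane | COc1cc(O[Si](C(C)C)(C(C)C)C(C)C)cc(OC)c1Br | intermediate
8 | [2,6-dimethoxy-4-(triisopropylsilyloxy)phenyl]lithium | [Li]c1c(OC)cc(O[Si](C(C)C)(C(C)C)C(C)C)cc1OC | intermediate (not isolated)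
9 | [2,6-dimethoxy-4-(triisopropylsilyloxy)phenyl]zinc chloride | Cl[Zn]c1c(OC)cc(O[Si](C(C)C)(C(C)C)C(C)C)cc1OC | intermediate (not isolated)
10 | 8-[2,6-dimethoxy-4-(triisopropylsilyloxy)phenyl]-7-methoxychromen-2-one | COc1cc(O[Si](C(C)C)(C(C)C)C(C)C)cc(OC)c1-c1c(OC)ccc2ccc(=O)oc12 | intermediate
11 | 8-(4-hydroxy-2,6-dimethoxyphenyl)-7-methoxychromen-2-one | COc1cc(O)cc(OC)c1-c1c(OC)ccc2ccc(=O)oc12 | intermediate
12 | 1-ethynyl-4-methoxybenzene | C#Cc1ccc(OC)cc1 | starting material
13 | lithium (4-methoxyphenyl)acetylide | [Li]C#Cc1ccc(OC)cc1 | intermediate (not isolated)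
14 | tert-butyl 3-(4-methoxyphenyl)prop-2-ynoate | COc1ccc(C#CC(=O)OC(C)(C)C)cc1 | intermediate
15 | tert-butyl (Z)-3-[3,5-dimethoxy-4-(7-methoxy-2-oxochromen-8-yl)phenoxy]-3-(4-methoxyphenyl)prop-2-enoate | CC(C)(C)OC(=O)/C=C(\Oc1cc(OC)c(-c2c(OC)ccc3ccc(=O)oc23)c(OC)c1)c1ccc(OC)cc1 | intermediate
16 | (Z)-3-[3,5-dimethoxy-4-(7-methoxy-2-oxochromen-8-yl)phenoxy]-3-(4-methoxyphenyl)prop-2-enoic acid | O=C(O)/C=C(\Oc1cc(OC)c(-c2c(OC)ccc3ccc(=O)oc23)c(OC)c1)c1ccc(OC)cc1 | intermediate
17 | 5,7-dimethoxy-6-(7-methoxy-2-oxochromen-8-yl)-2-(4-methoxyphenyl)chromen-4-one | COc1ccc(-c2cc(=O)c3c(OC)c(-c4c(OC)ccc5ccc(=O)oc45)c(OC)cc3o2)cc1 | intermediate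
18 | 5,7-dihydroxy-6-(7-hydroxy-2-oxochromen-8-yl)-2-(4-hydroxyphenyl)chromen-4-one | O=c1ccc2ccc(O)c(-c3c(O)cc4oc(-c5ccc(O)cc5)cc(=O)c4c3O)c2o1 | target

**Count and risks**

Total steps: 11. Longest linear sequence: 8 steps (steps 3, 4, 5, 6, 8, 9, 10, 11; the coumarin branch through steps 1 and 2 is equally long).

Step 5. Transmetalation and reductive elimination at a palladium centre carrying two di-ortho-substituted aryl groups may be slow, so that protonation of the arylzinc and reduction of the C–I bond of 3 could overtake the coupling. The fallback changes the nucleophile from zinc to boron. It sets out from 7: bromine–lithium exchange (n-BuLi, THF, −78 °C) and quenching with 2-isopropoxy-4,4,5,5-tetramethyl-1,3,2-dioxaborolane should give 2-[2,6-dimethoxy-4-(triisopropylsilyloxy)phenyl]-4,4,5,5-tetramethyl-1,3,2-dioxaborolane F1. Suzuki–Miyaura coupling of this isolable boronate with 3 (Pd(OAc)2, SPhos, anhydrous K3PO4, toluene, 100 °C) comes back to the route at 10.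

Step 8. The 4-methoxyphenyl group lowers the electrophilicity of the β-carbon and the tert-butyl ester adds bulk, so the conjugate addition may stall, and forcing it may allow reversal of the addition or attack of the phenoxide on the coumarin. The fallback replaces addition to the alkyne by substitution at a vinyl halide. It sets out from 14: hydroiodination (NaI, AcOH, 90 °C) should give tert-butyl (Z)-3-iodo-3-(4-methoxyphenyl)prop-2-enoate F2 by anti addition. Ullmann-type C–O coupling of this iodide with phenol 11 (CuI, N,N-dimethylglycine, Cs2CO3, dioxane, 90 °C) should proceed with retention of the alkene geometry and comes back at 15.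

Step 10. In the strong Brønsted acid, protonation of the enol ether at C2 may lead to cleavage of the aryl–oxygen–vinyl linkage before acylation, after which the released phenol could recombine through carbon (a Pechmann-type path); sulfonation of ring A is a lesser risk. The fallback moves the activation from a superacid medium to a discrete acyl chloride and a Lewis acid. It sets out from 16: oxalyl chloride with catalytic DMF in CH2Cl2 at 0 °C should give (Z)-3-[3,5-dimethoxy-4-(7-methoxy-2-oxochromen-8-yl)phenoxy]-3-(4-methoxyphenyl)prop-2-enoyl chloride F3. Friedel–Crafts closure of this chloride with SnCl4 in CH2Cl2 at −20 °C → rt forms the same C4–C4a bond and comes back at 17.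

**Further compounds**

F1 | step 5 | 2-[2,6-dimethoxy-4-(triisopropylsilyloxy)phenyl]-4,4,5,5-tetramethyl-1,3,2-dioxaborolane | COc1cc(O[Si](C(C)C)(C(C)C)C(C)C)cc(OC)c1B1OC(C)(C)C(C)(C)O1
F2 | step 8 | tert-butyl (Z)-3-iodo-3-(4-methoxyphenyl)prop-2-enoate | CC(C)(C)OC(=O)/C=C(\I)c1ccc(OC)cc1
F3 | step 10 | (Z)-3-[3,5-dimethoxy-4-(7-methoxy-2-oxochromen-8-yl)phenoxy]-3-(4-methoxyphenyl)prop-2-enoyl chloride | O=C(Cl)/C=C(\Oc1cc(OC)c(-c2c(OC)ccc3ccc(=O)oc23)c(OC)c1)c1ccc(OC)cc1
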